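**Retrosynthetic overview**

1. The C11–O aryl ether is made last, by Mitsunobu coupling of diol 18 with scopoletin. The axial 3-hydroxyl comes from trans-diaxial hydride opening of a 2,3-epoxide, placed on the C2=C3 alkene whose position the cycloadduct's enol ether defines.
2. C9–C11 is formed by a Still–Wittig [2,3] shift from a C7 alkoxide, obtained by Wharton transposition of a 7,8-epoxy-9-ketone. This delivers C11 to the face anti to the C10 methyl and leaves the C7=C8 alkene.
3. The C2 and C6 oxygens are removed only through trigonal carbon (enol triflates, Pd/formate), because any group on the methyl-bearing face at C2 or C6 is syn-axial to both the C4 and C10 methyls.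
4. Ring A is disconnected by an enantioselective quinone Diels–Alder reaction (bonds C1–C10 and C4–C5). The feature the plan rests on: ring B with the quaternary C10 methyl, the C5 ring-fusion CH and the C7=C8(CH3) alkene is the carbon pattern of 2,6-dimethyl-1,4-benzoquinone, and C1–C4 with the C4 gem-dimethyl group is the silyl dienol ether of mesityl oxide.
5. Ring order: ring B is bought as the quinone, ring A is closed in step 2, and the coumarin is bought and attached in step 14.

Key step: step 2

Conventions: drimane numbering is used (C3 carbinol, C4 gem-dimethyl, C5 ring-fusion CH, C7=C8 with the C8 methyl, C9 bearing C11, C10 with the angular methyl). "11-Nordrimane" is the 4,4,8,10-tetramethyldecalin core. "Anti" and "syn" give the face of the decalin relative to the C10 methyl.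

Assumption: the facial sense of the catalyst is taken from its α-C–H···O binding model as calibrated on acrylate dienophiles, under which the (S)-diphenylprolinol-derived catalyst gives (10R); if the sense found is the opposite, the (R)-prolinol-derived antipode is used and nothing else changes.

**Route**

Step 1
Reactants: 1 mesityl oxide
Product: 2 2-(tert-butyldimethylsilyloxy)-4-methylpenta-1,3-diene
Conditions: TBSOTf, Et3N, CH2Cl2, 0 °C
Reagents that add atoms: tert-butyldimethylsilyl triflate, CC(C)(C)[Si](C)(C)OS(=O)(=O)C(F)(F)F
Why: Soft enolisation (O-silylation, then loss of a proton from the methyl group on the carbonyl carbon) should give the cross-conjugated 2-silyloxy diene, a silyl dienol ether formation.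

Step 2
Reactants: 2 2-(tert-butyldimethylsilyloxy)-4-methylpenta-1,3-diene; 3 2,6-dimethyl-1,4-benzoquinone
Product: 4 cis-fused (10R)-2-(tert-butyldimethylsilyloxy)-11-nordrima-2,7-diene-6,9-dione (H5 syn to the C10 methyl)
Conditions: (S)-3,3-diphenyl-1-(2-methylphenyl)tetrahydro-1H,3H-pyrrolo[1,2-c][1,3,2]oxazaborole (0.2 equiv, from (S)-α,α-diphenylprolinol and tri-o-tolylboroxine), HN(SO2CF3)2 (0.18 equiv), CH2Cl2, −78 to −40 °C
Reagents that add atoms: none
Why: The N-protonated oxazaborolidine binds the quinone carbonyl flanked by two vinylic C–H bonds (future C6) at the lone pair syn to an α-C–H, which makes the methyl-bearing β-carbon (future C10) the electrophilic terminus, and the nucleophilic CH2 end of the silyl dienol ether bonds there while the CMe2 end closes onto the adjacent CH carbon (C4–C5) in a concerted but strongly asynchronous [4+2] cycloaddition. The closest known reaction type is the oxazaborolidinium-catalysed enantioselective Diels–Alder reaction of 2-silyloxy-1,3-dienes with unsymmetrical 1,4-benzoquinones. Ring A is closed as a six-membered carbocycle by suprafacial addition across the quinone C5=C10 bond, so the fusion is cis and H5 lies syn to the C10 methyl. C10 is set as R by the catalyst, whose carbinol phenyl group shields one face of the bound quinone so that the diene adds to the open face, and C5 follows from the suprafacial addition and is corrected in step 5. The step needs regioselectivity (C1 to C10, C4 to C5) and face selectivity, secured respectively by pairing the diene's nucleophilic terminus with the β-carbon of the activated enone unit and by the two-point binding (B–O coordination plus α-C–H···O contact), while the two C=C bonds of 3 are symmetry-equivalent so that no site selectivity arises. The dimethylated diene terminus slows the second bond formation, which the cationic Lewis acid should tolerate because the first bond forms in a Mukaiyama–Michael-like manner.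

Step 3
Reactants: 4 cis-fused (10R)-2-(tert-butyldimethylsilyloxy)-11-nordrima-2,7-diene-6,9-dione
Product: 5 cis-fused (10R)-2-(trifluoromethanesulfonyloxy)-11-nordrima-2,7-diene-6,9-dione
Conditions: CsF, PhNTf2, DME, rt
Reagents that add atoms: N-phenylbis(trifluoromethanesulfonimide), O=S(=O)(N(c1ccccc1)S(=O)(=O)C(F)(F)F)C(F)(F)F
Why: Fluoride-induced desilylation in the presence of PhNTf2 should trap the regiodefined C2 enolate on oxygen faster than it can exchange protons (silyl enol ether to enol triflate conversion), which stores the C2=C3 position in a form that survives acid, zinc and base.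

Step 4
Reactants: 5 cis-fused (10R)-2-(trifluoromethanesulfonyloxy)-11-nordrima-2,7-diene-6,9-dione
Product: 6 cis-fused (10R)-2-(trifluoromethanesulfonyloxy)-11-nordrim-2-ene-6,9-dione (C8 not controlled)
Conditions: Zn dust, AcOH, rt
Reagents that add atoms: none
Why: Zinc in acetic acid reduces the electron-poor C7=C8 bond of the ene-1,4-dione by electron transfer and protonation (dissolving-metal conjugate reduction), the vinyl triflate being inert, and the C8 configuration formed here is of no consequence because C8 becomes trigonal again in step 7.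

Step 5
Reactants: 6 cis-fused (10R)-2-(trifluoromethanesulfonyloxy)-11-nordrim-2-ene-6,9-dione
Product: 7 trans-fused (10R)-2-(trifluoromethanesulfonyloxy)-11-nordrim-2-ene-6,9-dione (H5 anti to the C10 methyl, C8 methyl equatorial)
Conditions: DBU (0.3 equiv), toluene, 60 °C
Reagents that add atoms: none
Why: Base-mediated epimerisation through the C6 enolate should move C5 to the trans fusion, because in this chair-form dione the cis isomer has to hold a C4 methyl over ring B against the axial C7 hydrogen, and the same conditions bring the C8 methyl into the equatorial position.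

Step 6
Reactants: 7 trans-fused (10R)-2-(trifluoromethanesulfonyloxy)-11-nordrim-2-ene-6,9-dione
Product: 8 trans-fused (10R)-2,6-bis(trifluoromethanesulfonyloxy)-11-nordrima-2,6-dien-9-one
Conditions: KN(SiMe3)2, THF, −78 °C; then PhNTf2, −78 to 0 °C
Reagents that add atoms: N-phenylbis(trifluoromethanesulfonimide), O=S(=O)(N(c1ccccc1)S(=O)(=O)C(F)(F)F)C(F)(F)F
Why: Kinetic deprotonation takes the only methylene flanking a ketone (C7; the C5 and C8 hydrogens are tertiary and shielded) and O-triflation of the C6 enolate (enol triflate formation) removes the C6 carbonyl as a trigonal carbon, after which C5 can no longer epimerise.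

Step 7
Reactants: 8 trans-fused (10R)-2,6-bis(trifluoromethanesulfonyloxy)-11-nordrima-2,6-dien-9-one
Product: 10 trans-fused (10R)-11-nordrima-2,7-dien-9-one, via deconjugated ketone 9 (not isolated)
Conditions: Pd(OAc)2 (0.05 equiv), PPh3, HCO2H, n-Bu3N, DMF, 60 °C; then DBU, rt
Reagents that add atoms: none
Why: Palladium-catalysed formate reduction replaces both vinyl C–OTf bonds by C–H (hydride transfer to the vinylpalladium intermediates), and DBU then moves the β,γ-double bond into conjugation through the dienolate, so that C2 and C6 lose their oxygen without a tetrahedral intermediate on the hindered face.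

Step 8
Reactants: 10 trans-fused (10R)-11-nordrima-2,7-dien-9-one
Product: 11 2,3-epoxy-11-nordrim-7-en-9-one (epoxide oxygen anti to the C10 methyl)
Conditions: mCPBA, CH2Cl2, 0 °C
Reagents that add atoms: 3-chloroperoxybenzoic acid, OOC(=O)c1cccc(Cl)c1
Why: Peracid (Prilezhaev) epoxidation takes the isolated C2=C3 alkene and not the electron-poor enone, from the face anti to the pseudo-axial C4 methyl and the C10 methyl, which sets the C3–O bond anti to the C10 methyl (cis to H5).

Step 9
Reactants: 11 2,3-epoxy-11-nordrim-7-en-9-one
Product: 12 2,3:7,8-diepoxy-11-nordriman-9-one (both epoxide oxygens anti to the C10 methyl)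
Conditions: H2O2 (30% aq), NaOH (cat.), MeOH, 0 °C
Reagents that add atoms: hydrogen peroxide, OO
Why: Nucleophilic (Weitz–Scheffer) epoxidation of the α-methyl enone: hydroperoxide adds to C7 axially on the face anti to the C10 methyl and the enolate closes the oxirane, which sets the C7–O bond on that face.

Step 10
Reactants: 12 2,3:7,8-diepoxy-11-nordriman-9-one
Product: 14 2,3-epoxy-11-nordrim-8-en-7-ol (7-hydroxyl anti to the C10 methyl), via C9 hydrazone 13 (not isolated)
Conditions: N2H4·H2O, AcOH (cat.), MeOH, 0 °C to rt
Reagents that add atoms: none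
Why: Wharton transposition: the hydrazone opens the oxirane at C8 to an alkenyl diazene that loses N2, giving the C8=C9 alkene and the C7 alcohol, whose C–O bond is not touched so that its configuration is retained.

Step 11
Reactants: 14 2,3-epoxy-11-nordrim-8-en-7-ol
Product: 15 7-O-(tributylstannylmethyl) ether of 14
Conditions: KH, Bu3SnCH2I, THF, 0 °C to rt
Reagents that add atoms: (iodomethyl)tributylstannane, CCCC[Sn](CCCC)(CCCC)CI
Why: Williamson etherification of the potassium alkoxide with the primary iodide gives the α-stannyl methyl ether needed for tin–lithium exchange.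

Step 12
Reactants: 15 7-O-(tributylstannylmethyl) ether of 14
Product: 17 2,3-epoxy-9-epi-drim-7-en-11-ol (C11 anti to the C10 methyl), via lithiomethyl ether 16 (not isolated)
Conditions: n-BuLi, THF, −78 to 0 °C
Reagents that add atoms: none
Why: Still–Wittig rearrangement: tin–lithium exchange gives the α-alkoxy carbanion, which shifts [2,3] suprafacially across the allyl unit, so C11 bonds to C9 on the face that carried the C7 oxygen (anti to the C10 methyl, the axial and less hindered approach), setting C9, and the alkene moves to C7=C8.

Step 13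
Reactants: 17 2,3-epoxy-9-epi-drim-7-en-11-ol
Product: 18 (3S,5S,9S,10R)-drim-7-ene-3,11-diol (3-hydroxyl axial and anti to the C10 methyl, C11 anti)
Conditions: LiAlH4, THF, reflux
Reagents that add atoms: none
Why: LiAlH4 opens the 2,3-epoxide in the trans-diaxial (Fürst–Plattner) sense by axial hydride attack at C2, the only alternative being attack at neopentyl C3 through a twist-boat, so the axial 3-hydroxyl anti to the C10 methyl results with the C3–O bond formed in step 8 untouched.

Step 14
Reactants: 18 (3S,5S,9S,10R)-drim-7-ene-3,11-diol; 19 scopoletin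
Product: 20 7-{[(3S,5S,9S,10R)-3-hydroxydrim-7-en-11-yl]oxy}-6-methoxycoumarin (CNP0218138.1)
Conditions: PPh3, DIAD, THF, 0 °C to rt
Reagents that add atoms: none
Why: Mitsunobu etherification: the acidic 7-hydroxyl of scopoletin displaces the activated primary C11 alkoxyphosphonium, while the axial, neopentyl-type C3 hydroxyl is too hindered to react, giving the target.

**Compound list**

1 | mesityl oxide (4-methylpent-3-en-2-one) | CC(=O)C=C(C)C | starting material
2 | 2-(tert-butyldimethylsilyloxy)-4-methylpenta-1,3-diene | C=C(O[Si](C)(C)C(C)(C)C)C=C(C)C | intermediate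
3 | 2,6-dimethyl-1,4-benzoquinone | CC1=CC(=O)C=C(C)C1=O | starting material
4 | cis-fused (10R)-2-(tert-butyldimethylsilyloxy)-11-nordrima-2,7-diene-6,9-dione | O=C1C(C)=CC(=O)[C@H]2C(C)(C)C=C(O[Si](C)(C)C(C)(C)C)C[C@]21C | intermediate
5 | cis-fused (10R)-2-(trifluoromethanesulfonyloxy)-11-nordrima-2,7-diene-6,9-dione | O=C1C(C)=CC(=O)[C@H]2C(C)(C)C=C(OS(=O)(=O)C(F)(F)F)C[C@]21C | intermediate
6 | cis-fused (10R)-2-(trifluoromethanesulfonyloxy)-11-nordrim-2-ene-6,9-dione, both C8 epimers | O=C1C(C)CC(=O)[C@H]2C(C)(C)C=C(OS(=O)(=O)C(F)(F)F)C[C@]21C | intermediate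
7 | trans-fused (10R)-2-(trifluoromethanesulfonyloxy)-11-nordrim-2-ene-6,9-dione, C8 methyl equatorial | O=C1[C@@H](C)CC(=O)[C@@H]2C(C)(C)C=C(OS(=O)(=O)C(F)(F)F)C[C@]21C | intermediate
8 | trans-fused (10R)-2,6-bis(trifluoromethanesulfonyloxy)-11-nordrima-2,6-dien-9-one | O=C1[C@@H](C)C=C(OS(=O)(=O)C(F)(F)F)[C@@H]2C(C)(C)C=C(OS(=O)(=O)C(F)(F)F)C[C@]21C | intermediate
9 | trans-fused (10R)-11-nordrima-2,6-dien-9-one | O=C1[C@@H](C)C=C[C@@H]2C(C)(C)C=CC[C@]21C | intermediate (not isolated)
10 | trans-fused (10R)-11-nordrima-2,7-dien-9-one | O=C1C(C)=CC[C@@H]2C(C)(C)C=CC[C@]21C | intermediate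
11 | 2,3-epoxy-11-nordrim-7-en-9-one, epoxide oxygen anti to the C10 methyl | O=C1C(C)=CC[C@@H]2C(C)(C)[C@H]3O[C@H]3C[C@]21C | intermediate
12 | 2,3:7,8-diepoxy-11-nordriman-9-one, both oxygens anti to the C10 methyl | O=C1[C@@]4(C)O[C@H]4C[C@@H]2C(C)(C)[C@H]3O[C@H]3C[C@]21C | intermediate
13 | C9 hydrazone of 12 | NN=C1[C@@]4(C)O[C@H]4C[C@@H]2C(C)(C)[C@H]3O[C@H]3C[C@]21C | intermediate (not isolated)
14 | 2,3-epoxy-11-nordrim-8-en-7-ol, 7-hydroxyl anti to the C10 methyl | C1=C(C)[C@@H](O)C[C@@H]2C(C)(C)[C@H]3O[C@H]3C[C@]21C | intermediate
15 | 7-O-(tributylstannylmethyl) ether of 14 | C1=C(C)[C@@H](OC[Sn](CCCC)(CCCC)CCCC)C[C@@H]2C(C)(C)[C@H]3O[C@H]3C[C@]21C | intermediate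
16 | 7-O-(lithiomethyl) ether of 14 | C1=C(C)[C@@H](OC[Li])C[C@@H]2C(C)(C)[C@H]3O[C@H]3C[C@]21C | intermediate (not isolated)
17 | 2,3-epoxy-9-epi-drim-7-en-11-ol, C11 anti to the C10 methyl | OC[C@H]1C(C)=CC[C@@H]2C(C)(C)[C@H]3O[C@H]3C[C@]21C | intermediate
18 | (3S,5S,9S,10R)-drim-7-ene-3,11-diol | OC[C@H]1C(C)=CC[C@@H]2C(C)(C)[C@@H](O)CC[C@]21C | intermediate
19 | scopoletin (7-hydroxy-6-methoxycoumarin) | COc1cc2ccc(=O)oc2cc1O | starting material
20 | 7-{[(3S,5S,9S,10R)-3-hydroxydrim-7-en-11-yl]oxy}-6-methoxycoumarin | COc1cc2ccc(=O)oc2cc1OC[C@H]1C(C)=CC[C@@H]2C(C)(C)[C@@H](O)CC[C@]21C | target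

**Step count and risks**

Total step count: 14. Longest linear sequence: 14 steps (1 to 20); 3 and 19 are bought and enter at steps 2 and 14.

Steps most likely to fail:

Step 2. The second bond may fail to close: at the dimethylated diene terminus the addition can stall after the first C–C bond, leaving the Mukaiyama–Michael adduct, and the acid-activated catalyst may also protodesilylate the diene. The fallback sets out from 2 and 3 and returns at 4. The arrested addition is accepted: the same catalyst is used for the Mukaiyama–Michael addition alone, and aqueous work-up should give (R)-2,6-dimethyl-6-(4-methyl-2-oxopent-3-en-1-yl)cyclohex-2-ene-1,4-dione F1, in which C10 is already set. Ring A is then closed in a second operation by a Michael-initiated ring closure: LiN(SiMe3)2 (THF, −78 °C) deprotonates the ring methylene α to the C6 carbonyl, the enolate adds to the CMe2 carbon of the side-chain enone, and the resulting C2 enolate is trapped with TBSCl/DMPU. This returns 4; a mixture of C5 epimers is of no concern because C5 is equilibrated in step 5.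

Step 5. The thermodynamic equilibrium at C5 may not lie far enough on the trans side, because C9 is trigonal and offers no axial hydrogen to penalise the cis isomer. The fallback sets out from 4 and returns at 10, and sets C5 by a stereoelectronically controlled reduction instead of an equilibrium. i-Bu2AlH (CH2Cl2, −78 °C) reduces the less hindered C6 carbonyl of 4 to the cis-fused 6-hydroxy-7-en-9-one F2, with the silyl enol ether intact and the C6 configuration irrelevant. Dehydration across C5–C6 with Ph2S[OC(CF3)2Ph]2 gives the linear 2-silyloxy-2,5,7-trien-9-one F3, which removes the C6 oxygen and erases C5. Li in liquid NH3/THF with t-BuOH (−78 °C, NH4Cl quench) adds hydrogen at the dienone terminus C5 with the new C–H bond axial to ring B and anti to the C10 methyl, so the trans fusion is formed under kinetic control, and α-protonation gives the deconjugated trans-fused ketone F4. DBU conjugates this to the trans-fused enone F5, CsF/PhNTf2 converts the silyl enol ether into the vinyl triflate F6, and Pd(OAc)2/PPh3/HCO2H/n-Bu3N reduction gives 10.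

Step 12. A [1,2] shift or simple protonation of the α-alkoxy organolithium may compete with the [2,3] shift, because C9 is next to the quaternary C10. The fallback sets out from 14 and returns at 17, and uses the same suprafacial 1,3-transfer with a carbene in place of the carbanion. Heating 14 with Me2NCH(OMe)2 (xylene, 140 °C) forms the alkoxy(dimethylamino)carbene, whose [2,3] shift should give the N,N-dimethyl amide F7 with the carboxamide carbon on C9 anti to the C10 methyl. LiNH2BH3 (THF, rt) then reduces the tertiary amide to the primary alcohol 17.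

Further compounds
F1 | step 2 | (R)-2,6-dimethyl-6-(4-methyl-2-oxopent-3-en-1-yl)cyclohex-2-ene-1,4-dione | O=C1C(C)=CC(=O)C[C@@]1(C)CC(=O)C=C(C)C
F2 | step 5 | cis-fused (10R)-2-(tert-butyldimethylsilyloxy)-6-hydroxy-11-nordrima-2,7-dien-9-one, both C6 epimers | O=C1C(C)=CC(O)[C@H]2C(C)(C)C=C(O[Si](C)(C)C(C)(C)C)C[C@]21C
F3 | step 5 | (10R)-2-(tert-butyldimethylsilyloxy)-11-nordrima-2,5,7-trien-9-one | O=C1C(C)=CC=C2C(C)(C)C=C(O[Si](C)(C)C(C)(C)C)C[C@]21C
F4 | step 5 | trans-fused (10R)-2-(tert-butyldimethylsilyloxy)-11-nordrima-2,6-dien-9-one, both C8 epimers | O=C1C(C)C=C[C@@H]2C(C)(C)C=C(O[Si](C)(C)C(C)(C)C)C[C@]21C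
F5 | step 5 | trans-fused (10R)-2-(tert-butyldimethylsilyloxy)-11-nordrima-2,7-dien-9-one | O=C1C(C)=CC[C@@H]2C(C)(C)C=C(O[Si](C)(C)C(C)(C)C)C[C@]21C
F6 | step 5 | trans-fused (10R)-2-(trifluoromethanesulfonyloxy)-11-nordrima-2,7-dien-9-one | O=C1C(C)=CC[C@@H]2C(C)(C)C=C(OS(=O)(=O)C(F)(F)F)C[C@]21C
F7 | step 12 | 2,3-epoxy-N,N-dimethyl-9-epi-drim-7-en-11-amide, carboxamide anti to the C10 methyl | CN(C)C(=O)[C@H]1C(C)=CC[C@@H]2C(C)(C)[C@H]3O[C@H]3C[C@]21C
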